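**Plan**

- Rings are lettered A (3,5-dihydroxyphenyl end) to H (2,4,6-trihydroxyphenyl end), and in each ring C1 bears the oxygen that points toward ring A. Rings C, E and G carry aryloxy groups at C1 and C4 (para) and hydroxyls at C2 and C6. In each of them C3–C4 can therefore come from the ethynyl ether of the next ring, and C2–C1–C6–C5 from a vinylketene built from the aryloxyketene of the preceding ring and ethoxyacetylene.
- Retrosynthesis: first the nineteen O-alkyl bonds (global dealkylation). Then rings G, E and C in turn, each cut at C2–C3 and C4–C5 (plus C1–C2, the cyclobutenone bond that opens and re-forms) into a 4-aryloxy-3-ethoxycyclobutenone and an aryl ethynyl ether.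
- Each cyclobutenone is cut to an aryloxyacetic acid and ethoxyacetylene, and the A–B ether to an Ullmann pair. Rings B, D and F all come from one phenol, 6-(benzyloxy)-2,3,4-trimethoxyphenol, made from 3,4,5-trimethoxyphenol.
- Forward: A-B phenol → cyclobutenone → ring C closes and joins D → methylate, debenzylate, new cyclobutenone → ring E closes and joins F → same operations → ring G closes and joins H → BBr3.
- Stereochemistry: the target has no stereocentre. The racemic centres of the cyclobutenones and cyclohexadienones are transient and vanish on aromatisation.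

Key step: step 12

Remark on the chemistry: "A-B" means the 2-(3,5-dimethoxyphenoxy)-3,4,5-trimethoxyphenyl unit, and D2 or F2 means C2 of ring D or F. Racemic sp3 centres are drawn without configuration. The dichlorovinyl ethers are assumed E (anti addition) and the vinylketenes to have the aryloxy group turned outward. 3,4,5-Trimethoxyphenol, 1-bromo-3,5-dimethoxybenzene, 2,4,6-trimethoxyphenol and ethoxyacetylene are taken as purchasable.

**Route**

Step 1
Reactants: 1 3,4,5-trimethoxyphenol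
Product: 2 5-(benzyloxy)-1,2,3-trimethoxybenzene
Conditions: BnBr, K2CO3, DMF, rt
Reagents that add atoms: benzyl bromide, BrCc1ccccc1
Why: Williamson O-benzylation of the only phenol installs a group that survives the later base, organolithium and thermal steps and is removed by hydrogenolysis.

Step 2
Reactants: 2 5-(benzyloxy)-1,2,3-trimethoxybenzene
Product: 4 6-(benzyloxy)-2,3,4-trimethoxybenzaldehyde, via aryl iminium chloride 3 (not isolated)
Conditions: POCl3, DMF, 0 °C to 70 °C; then H2O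
Reagents that add atoms: N,N-dimethylformamide, CN(C)C=O; water, O
Why: Vilsmeier–Haack formylation attacks one of the two equivalent ring positions flanked by OBn and OMe, so a single aldehyde should form after hydrolysis of the iminium salt.

Step 3
Reactants: 4 6-(benzyloxy)-2,3,4-trimethoxybenzaldehyde
Product: 6 6-(benzyloxy)-2,3,4-trimethoxyphenol, via aryl formate 5 (not isolated)
Conditions: mCPBA, CH2Cl2, 0 °C to rt; then cat. K2CO3, MeOH, rt
Reagents that add atoms: meta-chloroperoxybenzoic acid, OOC(=O)c1cccc(Cl)c1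
Why: Baeyer–Villiger (Dakin-type) oxidation of an alkoxy-rich benzaldehyde proceeds by aryl migration to the formate, which mild methanolysis cleaves to the phenol without touching the benzyl ether.

Step 4
Reactants: 6 6-(benzyloxy)-2,3,4-trimethoxyphenol; 7 1-bromo-3,5-dimethoxybenzene
Product: 8 1-(benzyloxy)-2-(3,5-dimethoxyphenoxy)-3,4,5-trimethoxybenzene
Conditions: CuI (10 mol %), picolinic acid (20 mol %), K3PO4, DMSO, 90 °C, argon
Reagents that add atoms: none
Why: Ullmann-type copper-catalysed diaryl ether synthesis with picolinic acid as ligand is the established way to couple di-ortho-substituted phenols with aryl bromides.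

Step 5
Reactants: 8 1-(benzyloxy)-2-(3,5-dimethoxyphenoxy)-3,4,5-trimethoxybenzene
Product: 9 2-(3,5-dimethoxyphenoxy)-3,4,5-trimethoxyphenol (A-B phenol)
Conditions: H2 (1 atm), 10% Pd/C, EtOAc/MeOH, rt
Reagents that add atoms: none
Why: Catalytic hydrogenolysis cleaves only the benzylic C–O bond and leaves the diaryl ether and the methyl ethers intact.

Step 6
Reactants: 6 6-(benzyloxy)-2,3,4-trimethoxyphenol
Product: 10 1-(benzyloxy)-2-{[(E)-1,2-dichloroethenyl]oxy}-3,4,5-trimethoxybenzene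
Conditions: Cl2C=CHCl, K2CO3, DMF, 70 °C
Reagents that add atoms: trichloroethylene, ClC=C(Cl)Cl
Why: Base converts trichloroethylene to dichloroacetylene, to which the phenoxide adds anti to give the (E)-dichlorovinyl ether (first stage of the Greene ynol ether synthesis).

Step 7
Reactants: 10 1-(benzyloxy)-2-{[(E)-1,2-dichloroethenyl]oxy}-3,4,5-trimethoxybenzene
Product: 13 1-(benzyloxy)-2-(ethynyloxy)-3,4,5-trimethoxybenzene, via chloroethynyl ether 11 (not isolated), via lithium acetylide 12 (not isolated)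
Conditions: n-BuLi (2.2 equiv), Et2O, −78 °C to −40 °C; then H2O, −78 °C; used as a cold solution
Reagents that add atoms: none
Why: Deprotonation with loss of LiCl gives the chloroalkyne, chlorine–lithium exchange gives the acetylide and cold protonation gives the terminal aryl ynol ether (Greene elimination), the low temperature keeping ring metalation and benzylic deprotonation slow.

Step 8
Reactants: 14 2,4,6-trimethoxyphenol
Product: 15 2-{[(E)-1,2-dichloroethenyl]oxy}-1,3,5-trimethoxybenzene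
Conditions: Cl2C=CHCl, K2CO3, DMF, 70 °C
Reagents that add atoms: trichloroethylene, ClC=C(Cl)Cl
Why: The same anti addition of a phenoxide to dichloroacetylene formed in the flask as in step 6 (Greene synthesis, first stage).

Step 9
Reactants: 15 2-{[(E)-1,2-dichloroethenyl]oxy}-1,3,5-trimethoxybenzene
Product: 18 2-(ethynyloxy)-1,3,5-trimethoxybenzene, via chloroethynyl ether 16 (not isolated), via lithium acetylide 17 (not isolated)
Conditions: n-BuLi (2.2 equiv), Et2O, −78 °C to −40 °C; then H2O, −78 °C; used as a cold solution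
Reagents that add atoms: none
Why: The same elimination, chlorine–lithium exchange and protonation as in step 7 (Greene elimination).

Step 10
Reactants: 9 2-(3,5-dimethoxyphenoxy)-3,4,5-trimethoxyphenol (A-B phenol)
Product: 19 [2-(3,5-dimethoxyphenoxy)-3,4,5-trimethoxyphenoxy]acetic acid (A-B acid)
Conditions: NaH (2.5 equiv), BrCH2CO2H, THF/DMF, 0 °C to 50 °C; then aq HCl
Reagents that add atoms: bromoacetic acid, OC(=O)CBr
Why: Williamson alkylation of the sodium phenoxide with sodium bromoacetate is the classical one-step route to aryloxyacetic acids.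

Step 11
Reactants: 19 A-B acid; 20 ethoxyacetylene
Product: 23 4-[2-(3,5-dimethoxyphenoxy)-3,4,5-trimethoxyphenoxy]-3-ethoxycyclobut-2-en-1-one (racemic), via A-B aryloxyacetyl chloride 21 (not isolated), via A-B aryloxyketene 22 (not isolated)
Conditions: (COCl)2, cat. DMF, CH2Cl2, 0 °C to rt, evaporate; then 20 (3 equiv), Et3N (slow addition), CH2Cl2, 0 °C to rt
Reagents that add atoms: none
Why: Dehydrochlorination of the acid chloride gives the electrophilic aryloxyketene, which undergoes the known ketene–alkoxyalkyne [2+2] cycloaddition, the nucleophilic terminal carbon of 20 bonding to the ketene carbonyl carbon so that OEt sits at C3 and the aryloxy group at C4 (racemic centre, lost later).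

Step 12
Reactants: 23 A-B cyclobutenone; 13 1-(benzyloxy)-2-(ethynyloxy)-3,4,5-trimethoxybenzene
Product: 28 tetramer phenol A-B-C-D (ring C 2-OH 6-OEt; ring D 2-OBn; other oxygens OMe), via A-B vinylketene 24 (not isolated), via A-B-D vinylcyclobutenone 25 (not isolated), via A-B-D dienylketene 26 (not isolated), via tetramer cyclohexadienone 27 (not isolated)
Conditions: 13 (1.5 equiv), toluene, 80 °C then 110 °C, argon
Reagents that add atoms: none
Why: Thermal 4π-electrocyclic opening of 23 gives vinylketene 24, which adds ynol ether 13 in a [2+2] cycloaddition (forming C2–C3 and C4–C5 of ring C); the 4-vinylcyclobutenone 25 reopens to dienylketene 26, which cyclises and tautomerises to phenol 28. The closest known reaction is the Danheiser benzannulation of 3-alkoxycyclobutenones with alkoxyalkynes to resorcinol monoethers, here with an aryl ynol ether and a 4-aryloxy substituent. Ring C closes by a thermal disrotatory 6π-electrocyclisation that re-forms C1–C2, giving cyclohexa-2,4-dienone 27 before enolisation. No stereocentre is created that persists, since the racemic centres of 23, 25 and 27 are all erased on aromatisation. The step needs O-D para to O-B, which is secured because the terminal (β) carbon of 13 is its nucleophilic site and bonds to the electrophilic ketene carbon; it also needs the cyclisable dienylketene geometry, which is supplied because opening of 25 is reversible and only the isomer with the vinyl group turned inward is drained, while outward rotation of the aryloxy donor in the first opening leaves hydrogen as the inward group at the closing terminus. Excess 13 should outpace ketene dimerisation, and any aryl ester formed by ketene capture by 28 can be cleaved with methanolic K2CO3 during work-up.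

Step 13
Reactants: 28 tetramer phenol A-B-C-D
Product: 29 tetramer methyl ether (ring C 2-OMe 6-OEt; ring D 2-OBn)
Conditions: MeI, K2CO3, DMF, rt
Reagents that add atoms: iodomethane, CI
Why: Williamson methylation caps the only free phenol so that the hydroxyl freed next on ring D is the single nucleophilic site.

Step 14
Reactants: 29 tetramer methyl ether
Product: 30 tetramer phenol with free D2-OH
Conditions: H2 (1 atm), 10% Pd/C, EtOAc/MeOH, rt
Reagents that add atoms: none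
Why: Hydrogenolysis removes the single benzyl ether without affecting alkyl aryl or diaryl ethers.

Step 15
Reactants: 30 tetramer phenol with free D2-OH
Product: 31 (tetramer-D2-oxy)acetic acid
Conditions: NaH (2.5 equiv), BrCH2CO2H, THF/DMF, 0 °C to 50 °C; then aq HCl
Reagents that add atoms: bromoacetic acid, OC(=O)CBr
Why: The same Williamson synthesis of an aryloxyacetic acid as in step 10.

Step 16
Reactants: 31 (tetramer-D2-oxy)acetic acid; 20 ethoxyacetylene
Product: 34 3-ethoxy-4-(tetramer-D2-oxy)cyclobut-2-en-1-one (racemic), via tetramer aryloxyacetyl chloride 32 (not isolated), via tetramer aryloxyketene 33 (not isolated)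
Conditions: (COCl)2, cat. DMF, CH2Cl2, 0 °C to rt, evaporate; then 20 (3 equiv), Et3N (slow addition), CH2Cl2, 0 °C to rt
Reagents that add atoms: none
Why: The same ketene–alkoxyalkyne [2+2] cycloaddition as in step 11, with the same regiochemistry.

Step 17
Reactants: 34 tetramer cyclobutenone; 13 1-(benzyloxy)-2-(ethynyloxy)-3,4,5-trimethoxybenzene
Product: 39 hexamer phenol A-B-C-D-E-F (ring E 2-OH 6-OEt; ring F 2-OBn), via tetramer vinylketene 35 (not isolated), via hexamer-stage vinylcyclobutenone 36 (not isolated), via hexamer-stage dienylketene 37 (not isolated), via hexamer cyclohexadienone 38 (not isolated)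
Conditions: 13 (1.5 equiv), toluene, 80 °C then 110 °C, argon
Reagents that add atoms: none
Why: Danheiser benzannulation as in step 12 builds ring E between rings D and F, with the same origin of the para relation of the two aryloxy groups.

Step 18
Reactants: 39 hexamer phenol
Product: 40 hexamer methyl ether (ring E 2-OMe 6-OEt; ring F 2-OBn)
Conditions: MeI, K2CO3, DMF, rt
Reagents that add atoms: iodomethane, CI
Why: Williamson methylation of the only free phenol, as in step 13.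

Step 19
Reactants: 40 hexamer methyl ether
Product: 41 hexamer phenol with free F2-OH
Conditions: H2 (1 atm), 10% Pd/C, EtOAc/MeOH, rt
Reagents that add atoms: none
Why: Benzyl ether hydrogenolysis as in step 14.

Step 20
Reactants: 41 hexamer phenol with free F2-OH
Product: 42 (hexamer-F2-oxy)acetic acid
Conditions: NaH (2.5 equiv), BrCH2CO2H, THF/DMF, 0 °C to 50 °C; then aq HCl
Reagents that add atoms: bromoacetic acid, OC(=O)CBr
Why: Williamson synthesis of the aryloxyacetic acid as in step 10.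

Step 21
Reactants: 42 (hexamer-F2-oxy)acetic acid; 20 ethoxyacetylene
Product: 45 3-ethoxy-4-(hexamer-F2-oxy)cyclobut-2-en-1-one (racemic), via hexamer aryloxyacetyl chloride 43 (not isolated), via hexamer aryloxyketene 44 (not isolated)
Conditions: (COCl)2, cat. DMF, CH2Cl2, 0 °C to rt, evaporate; then 20 (3 equiv), Et3N (slow addition), CH2Cl2, 0 °C to rt
Reagents that add atoms: none
Why: Ketene–alkoxyalkyne [2+2] cycloaddition as in step 11.

Step 22
Reactants: 45 hexamer cyclobutenone; 18 2-(ethynyloxy)-1,3,5-trimethoxybenzene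
Product: 50 octamer phenol A to H (ring G 2-OH 6-OEt; ring H 2,4,6-trimethoxyphenyl), via hexamer vinylketene 46 (not isolated), via octamer-stage vinylcyclobutenone 47 (not isolated), via octamer-stage dienylketene 48 (not isolated), via octamer cyclohexadienone 49 (not isolated)
Conditions: 18 (1.5 equiv), toluene, 80 °C then 110 °C, argon
Reagents that add atoms: none
Why: Danheiser benzannulation as in step 12 builds ring G between rings F and H and completes the octaphenyl chain.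

Step 23
Reactants: 50 octamer phenol
Product: 51 CNP0319661.0 (all twenty oxygens as free hydroxyls)
Conditions: BBr3 (excess), CH2Cl2, −78 °C to rt, argon; then H2O, 0 °C
Reagents that add atoms: none
Why: Lewis acid dealkylation of aryl methyl and ethyl ethers by bromide attack at the alkyl carbon of the boron-complexed ether removes all sixteen methyl and three ethyl groups, while the diaryl ether bonds offer no sp3 carbon and stay intact.

**Compound list**

1 | 3,4,5-trimethoxyphenol | COc1cc(O)cc(OC)c1OC | starting material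
2 | 5-(benzyloxy)-1,2,3-trimethoxybenzene | COc1cc(OCc2ccccc2)cc(OC)c1OC | intermediate
3 | [6-(benzyloxy)-2,3,4-trimethoxybenzylidene]dimethyliminium chloride (not isolated) | C[N+](C)=Cc1c(OCc2ccccc2)cc(OC)c(OC)c1OC.[Cl-] | intermediate
4 | 6-(benzyloxy)-2,3,4-trimethoxybenzaldehyde | O=Cc1c(OCc2ccccc2)cc(OC)c(OC)c1OC | intermediate
5 | 6-(benzyloxy)-2,3,4-trimethoxyphenyl formate (not isolated) | O=COc1c(OCc2ccccc2)cc(OC)c(OC)c1OC | intermediate
6 | 6-(benzyloxy)-2,3,4-trimethoxyphenol | Oc1c(OCc2ccccc2)cc(OC)c(OC)c1OC | intermediate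
7 | 1-bromo-3,5-dimethoxybenzene | COc1cc(Br)cc(OC)c1 | starting material
8 | 1-(benzyloxy)-2-(3,5-dimethoxyphenoxy)-3,4,5-trimethoxybenzene | COc1cc(OC)cc(Oc2c(OCc3ccccc3)cc(OC)c(OC)c2OC)c1 | intermediate
9 | 2-(3,5-dimethoxyphenoxy)-3,4,5-trimethoxyphenol (A-B phenol) | COc1cc(OC)cc(Oc2c(O)cc(OC)c(OC)c2OC)c1 | intermediate
10 | 1-(benzyloxy)-2-{[(E)-1,2-dichloroethenyl]oxy}-3,4,5-trimethoxybenzene | Cl/C=C(/Cl)Oc1c(OCc2ccccc2)cc(OC)c(OC)c1OC | intermediate
11 | 1-(benzyloxy)-2-[(chloroethynyl)oxy]-3,4,5-trimethoxybenzene (not isolated) | ClC#COc1c(OCc2ccccc2)cc(OC)c(OC)c1OC | intermediate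
12 | {[6-(benzyloxy)-2,3,4-trimethoxyphenoxy]ethynyl}lithium (not isolated) | [Li]C#COc1c(OCc2ccccc2)cc(OC)c(OC)c1OC | intermediate
13 | 1-(benzyloxy)-2-(ethynyloxy)-3,4,5-trimethoxybenzene (ethynyl ether for rings D and F) | C#COc1c(OCc2ccccc2)cc(OC)c(OC)c1OC | intermediate
14 | 2,4,6-trimethoxyphenol | COc1cc(OC)c(O)c(OC)c1 | starting material
15 | 2-{[(E)-1,2-dichloroethenyl]oxy}-1,3,5-trimethoxybenzene | Cl/C=C(/Cl)Oc1c(OC)cc(OC)cc1OC | intermediate
16 | 2-[(chloroethynyl)oxy]-1,3,5-trimethoxybenzene (not isolated) | ClC#COc1c(OC)cc(OC)cc1OC | intermediate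
17 | [(2,4,6-trimethoxyphenoxy)ethynyl]lithium (not isolated) | [Li]C#COc1c(OC)cc(OC)cc1OC | intermediate
18 | 2-(ethynyloxy)-1,3,5-trimethoxybenzene (ethynyl ether for ring H) | C#COc1c(OC)cc(OC)cc1OC | intermediate
19 | [2-(3,5-dimethoxyphenoxy)-3,4,5-trimethoxyphenoxy]acetic acid | OC(=O)COc1cc(OC)c(OC)c(OC)c1Oc1cc(OC)cc(OC)c1 | intermediate
20 | ethoxyacetylene | CCOC#C | starting material
21 | [2-(3,5-dimethoxyphenoxy)-3,4,5-trimethoxyphenoxy]acetyl chloride (not isolated) | ClC(=O)COc1cc(OC)c(OC)c(OC)c1Oc1cc(OC)cc(OC)c1 | intermediate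
22 | 2-[2-(3,5-dimethoxyphenoxy)-3,4,5-trimethoxyphenoxy]ethen-1-one, the A-B aryloxyketene (not isolated) | O=C=COc1cc(OC)c(OC)c(OC)c1Oc1cc(OC)cc(OC)c1 | intermediate
23 | 4-[2-(3,5-dimethoxyphenoxy)-3,4,5-trimethoxyphenoxy]-3-ethoxycyclobut-2-en-1-one (racemic) | O=C1C=C(OCC)C1Oc1cc(OC)c(OC)c(OC)c1Oc1cc(OC)cc(OC)c1 | intermediate
24 | (3Z)-4-[2-(3,5-dimethoxyphenoxy)-3,4,5-trimethoxyphenoxy]-3-ethoxybuta-1,3-dien-1-one (not isolated) | O=C=C/C(OCC)=C/Oc1cc(OC)c(OC)c(OC)c1Oc1cc(OC)cc(OC)c1 | intermediate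
25 | 3-[6-(benzyloxy)-2,3,4-trimethoxyphenoxy]-4-{(Z)-2-[2-(3,5-dimethoxyphenoxy)-3,4,5-trimethoxyphenoxy]-1-ethoxyethenyl}cyclobut-2-en-1-one (racemic, not isolated) | O=C1C=C(Oc2c(OCc3ccccc3)cc(OC)c(OC)c2OC)C1/C(OCC)=C/Oc1cc(OC)c(OC)c(OC)c1Oc1cc(OC)cc(OC)c1 | intermediate
26 | (3E,5Z)-3-[6-(benzyloxy)-2,3,4-trimethoxyphenoxy]-6-[2-(3,5-dimethoxyphenoxy)-3,4,5-trimethoxyphenoxy]-5-ethoxyhexa-1,3,5-trien-1-one (not isolated) | O=C=C/C(Oc1c(OCc2ccccc2)cc(OC)c(OC)c1OC)=C\C(OCC)=C\Oc1cc(OC)c(OC)c(OC)c1Oc1cc(OC)cc(OC)c1 | intermediate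
27 | 3-[6-(benzyloxy)-2,3,4-trimethoxyphenoxy]-6-[2-(3,5-dimethoxyphenoxy)-3,4,5-trimethoxyphenoxy]-5-ethoxycyclohexa-2,4-dien-1-one (racemic, not isolated) | O=C1C=C(Oc2c(OCc3ccccc3)cc(OC)c(OC)c2OC)C=C(OCC)C1Oc1cc(OC)c(OC)c(OC)c1Oc1cc(OC)cc(OC)c1 | intermediate
28 | 5-[6-(benzyloxy)-2,3,4-trimethoxyphenoxy]-2-[2-(3,5-dimethoxyphenoxy)-3,4,5-trimethoxyphenoxy]-3-ethoxyphenol (tetramer phenol A-B-C-D) | CCOc1cc(Oc2c(OCc3ccccc3)cc(OC)c(OC)c2OC)cc(O)c1Oc1cc(OC)c(OC)c(OC)c1Oc1cc(OC)cc(OC)c1 | intermediate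
29 | methyl ether of 28 (ring C 2-OMe 6-OEt; ring D 2-OBn) | CCOc1cc(Oc2c(OCc3ccccc3)cc(OC)c(OC)c2OC)cc(OC)c1Oc1cc(OC)c(OC)c(OC)c1Oc1cc(OC)cc(OC)c1 | intermediate
30 | debenzylated 29, tetramer phenol with free D2-OH | CCOc1cc(Oc2c(O)cc(OC)c(OC)c2OC)cc(OC)c1Oc1cc(OC)c(OC)c(OC)c1Oc1cc(OC)cc(OC)c1 | intermediate
31 | (tetramer-D2-oxy)acetic acid | OC(=O)COc1cc(OC)c(OC)c(OC)c1Oc1cc(OCC)c(Oc2cc(OC)c(OC)c(OC)c2Oc2cc(OC)cc(OC)c2)c(OC)c1 | intermediate
32 | (tetramer-D2-oxy)acetyl chloride (not isolated) | ClC(=O)COc1cc(OC)c(OC)c(OC)c1Oc1cc(OCC)c(Oc2cc(OC)c(OC)c(OC)c2Oc2cc(OC)cc(OC)c2)c(OC)c1 | intermediate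
33 | (tetramer-D2-oxy)ketene (not isolated) | O=C=COc1cc(OC)c(OC)c(OC)c1Oc1cc(OCC)c(Oc2cc(OC)c(OC)c(OC)c2Oc2cc(OC)cc(OC)c2)c(OC)c1 | intermediate
34 | 3-ethoxy-4-(tetramer-D2-oxy)cyclobut-2-en-1-one (racemic) | O=C1C=C(OCC)C1Oc1cc(OC)c(OC)c(OC)c1Oc1cc(OCC)c(Oc2cc(OC)c(OC)c(OC)c2Oc2cc(OC)cc(OC)c2)c(OC)c1 | intermediate
35 | (3Z)-3-ethoxy-4-(tetramer-D2-oxy)buta-1,3-dien-1-one (not isolated) | O=C=C/C(OCC)=C/Oc1cc(OC)c(OC)c(OC)c1Oc1cc(OCC)c(Oc2cc(OC)c(OC)c(OC)c2Oc2cc(OC)cc(OC)c2)c(OC)c1 | intermediate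
36 | 3-[6-(benzyloxy)-2,3,4-trimethoxyphenoxy]-4-[(Z)-1-ethoxy-2-(tetramer-D2-oxy)ethenyl]cyclobut-2-en-1-one (racemic, not isolated) | O=C1C=C(Oc2c(OCc3ccccc3)cc(OC)c(OC)c2OC)C1/C(OCC)=C/Oc1cc(OC)c(OC)c(OC)c1Oc1cc(OCC)c(Oc2cc(OC)c(OC)c(OC)c2Oc2cc(OC)cc(OC)c2)c(OC)c1 | intermediate
37 | (3E,5Z)-3-[6-(benzyloxy)-2,3,4-trimethoxyphenoxy]-5-ethoxy-6-(tetramer-D2-oxy)hexa-1,3,5-trien-1-one (not isolated) | O=C=C/C(Oc1c(OCc2ccccc2)cc(OC)c(OC)c1OC)=C\C(OCC)=C\Oc1cc(OC)c(OC)c(OC)c1Oc1cc(OCC)c(Oc2cc(OC)c(OC)c(OC)c2Oc2cc(OC)cc(OC)c2)c(OC)c1 | intermediate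
38 | 3-[6-(benzyloxy)-2,3,4-trimethoxyphenoxy]-5-ethoxy-6-(tetramer-D2-oxy)cyclohexa-2,4-dien-1-one (racemic, not isolated) | O=C1C=C(Oc2c(OCc3ccccc3)cc(OC)c(OC)c2OC)C=C(OCC)C1Oc1cc(OC)c(OC)c(OC)c1Oc1cc(OCC)c(Oc2cc(OC)c(OC)c(OC)c2Oc2cc(OC)cc(OC)c2)c(OC)c1 | intermediate
39 | hexamer phenol A to F (ring E 2-OH 6-OEt; ring F 2-OBn; ring C 2-OMe 6-OEt; other oxygens OMe) | CCOc1cc(Oc2c(OCc3ccccc3)cc(OC)c(OC)c2OC)cc(O)c1Oc1cc(OC)c(OC)c(OC)c1Oc1cc(OCC)c(Oc2cc(OC)c(OC)c(OC)c2Oc2cc(OC)cc(OC)c2)c(OC)c1 | intermediate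
40 | methyl ether of 39 (ring E 2-OMe 6-OEt; ring F 2-OBn) | CCOc1cc(Oc2c(OCc3ccccc3)cc(OC)c(OC)c2OC)cc(OC)c1Oc1cc(OC)c(OC)c(OC)c1Oc1cc(OCC)c(Oc2cc(OC)c(OC)c(OC)c2Oc2cc(OC)cc(OC)c2)c(OC)c1 | intermediate
41 | debenzylated 40, hexamer phenol with free F2-OH | CCOc1cc(Oc2c(O)cc(OC)c(OC)c2OC)cc(OC)c1Oc1cc(OC)c(OC)c(OC)c1Oc1cc(OCC)c(Oc2cc(OC)c(OC)c(OC)c2Oc2cc(OC)cc(OC)c2)c(OC)c1 | intermediate
42 | (hexamer-F2-oxy)acetic acid | OC(=O)COc1cc(OC)c(OC)c(OC)c1Oc1cc(OCC)c(Oc2cc(OC)c(OC)c(OC)c2Oc2cc(OCC)c(Oc3cc(OC)c(OC)c(OC)c3Oc3cc(OC)cc(OC)c3)c(OC)c2)c(OC)c1 | intermediate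
43 | (hexamer-F2-oxy)acetyl chloride (not isolated) | ClC(=O)COc1cc(OC)c(OC)c(OC)c1Oc1cc(OCC)c(Oc2cc(OC)c(OC)c(OC)c2Oc2cc(OCC)c(Oc3cc(OC)c(OC)c(OC)c3Oc3cc(OC)cc(OC)c3)c(OC)c2)c(OC)c1 | intermediate
44 | (hexamer-F2-oxy)ketene (not isolated) | O=C=COc1cc(OC)c(OC)c(OC)c1Oc1cc(OCC)c(Oc2cc(OC)c(OC)c(OC)c2Oc2cc(OCC)c(Oc3cc(OC)c(OC)c(OC)c3Oc3cc(OC)cc(OC)c3)c(OC)c2)c(OC)c1 | intermediate
45 | 3-ethoxy-4-(hexamer-F2-oxy)cyclobut-2-en-1-one (racemic) | O=C1C=C(OCC)C1Oc1cc(OC)c(OC)c(OC)c1Oc1cc(OCC)c(Oc2cc(OC)c(OC)c(OC)c2Oc2cc(OCC)c(Oc3cc(OC)c(OC)c(OC)c3Oc3cc(OC)cc(OC)c3)c(OC)c2)c(OC)c1 | intermediate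
46 | (3Z)-3-ethoxy-4-(hexamer-F2-oxy)buta-1,3-dien-1-one (not isolated) | O=C=C/C(OCC)=C/Oc1cc(OC)c(OC)c(OC)c1Oc1cc(OCC)c(Oc2cc(OC)c(OC)c(OC)c2Oc2cc(OCC)c(Oc3cc(OC)c(OC)c(OC)c3Oc3cc(OC)cc(OC)c3)c(OC)c2)c(OC)c1 | intermediate
47 | 4-[(Z)-1-ethoxy-2-(hexamer-F2-oxy)ethenyl]-3-(2,4,6-trimethoxyphenoxy)cyclobut-2-en-1-one (racemic, not isolated) | O=C1C=C(Oc2c(OC)cc(OC)cc2OC)C1/C(OCC)=C/Oc1cc(OC)c(OC)c(OC)c1Oc1cc(OCC)c(Oc2cc(OC)c(OC)c(OC)c2Oc2cc(OCC)c(Oc3cc(OC)c(OC)c(OC)c3Oc3cc(OC)cc(OC)c3)c(OC)c2)c(OC)c1 | intermediate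
48 | (3E,5Z)-5-ethoxy-6-(hexamer-F2-oxy)-3-(2,4,6-trimethoxyphenoxy)hexa-1,3,5-trien-1-one (not isolated) | O=C=C/C(Oc1c(OC)cc(OC)cc1OC)=C\C(OCC)=C\Oc1cc(OC)c(OC)c(OC)c1Oc1cc(OCC)c(Oc2cc(OC)c(OC)c(OC)c2Oc2cc(OCC)c(Oc3cc(OC)c(OC)c(OC)c3Oc3cc(OC)cc(OC)c3)c(OC)c2)c(OC)c1 | intermediate
49 | 5-ethoxy-6-(hexamer-F2-oxy)-3-(2,4,6-trimethoxyphenoxy)cyclohexa-2,4-dien-1-one (racemic, not isolated) | O=C1C=C(Oc2c(OC)cc(OC)cc2OC)C=C(OCC)C1Oc1cc(OC)c(OC)c(OC)c1Oc1cc(OCC)c(Oc2cc(OC)c(OC)c(OC)c2Oc2cc(OCC)c(Oc3cc(OC)c(OC)c(OC)c3Oc3cc(OC)cc(OC)c3)c(OC)c2)c(OC)c1 | intermediate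
50 | octamer phenol A to H (ring G 2-OH 6-OEt; rings C and E 2-OMe 6-OEt; all other oxygens OMe) | CCOc1cc(Oc2c(OC)cc(OC)cc2OC)cc(O)c1Oc1cc(OC)c(OC)c(OC)c1Oc1cc(OCC)c(Oc2cc(OC)c(OC)c(OC)c2Oc2cc(OCC)c(Oc3cc(OC)c(OC)c(OC)c3Oc3cc(OC)cc(OC)c3)c(OC)c2)c(OC)c1 | intermediate
51 | CNP0319661.0, the octaphenyl heptaether A to H with twenty free hydroxyls | Oc1cc(O)cc(Oc2c(Oc3c(O)cc(Oc4c(Oc5c(O)cc(Oc6c(Oc7c(O)cc(Oc8c(O)cc(O)cc8O)cc7O)cc(O)c(O)c6O)cc5O)cc(O)c(O)c4O)cc3O)cc(O)c(O)c2O)c1 | target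

**Count and risks**

Total step count: 23. Longest linear sequence: 19 steps (steps 1 to 5, then 10 to 23).

Steps most likely to fail:

Step 12 (and its repeats, steps 17 and 22). The terminal aryl ynol ether may self-condense on heating, or capture the vinylketene too slowly, so that ketene dimerisation and acylation of the product phenol take over; this grows worse as the cyclobutenone becomes larger. The fallback changes the alkyne component to a silyl-capped one with a traceless blocking group. It sets out from 10: the lithium acetylide 12 is generated as in step 7 but quenched with Me3SiCl instead of water, to give {[6-(benzyloxy)-2,3,4-trimethoxyphenoxy]ethynyl}trimethylsilane F1. This ynol ether can be stored and heated, and its silicon-bearing carbon is the more nucleophilic terminus, so the regiochemistry is reinforced. Heating F1 with 23 in toluene should give 5-[6-(benzyloxy)-2,3,4-trimethoxyphenoxy]-2-[2-(3,5-dimethoxyphenoxy)-3,4,5-trimethoxyphenoxy]-3-ethoxy-6-(trimethylsilyl)phenol F2. Protodesilylation of this ortho-silyl phenol with Bu4NF in THF returns to the route at 28.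

Step 11 (and its repeats, steps 16 and 21). Ketene dimerisation or acylation of the electron-rich rings may compete with capture by ethoxyacetylene, and the enol ether of the cyclobutenone may hydrolyse on isolation. The fallback reaches the same vinylketene without the cyclobutenone. It sets out from 9: O-alkylation with ethyl (E)-4-bromo-3-ethoxybut-2-enoate (K2CO3, acetone) gives ethyl (E)-4-[2-(3,5-dimethoxyphenoxy)-3,4,5-trimethoxyphenoxy]-3-ethoxybut-2-enoate F3. Saponification (LiOH, THF/H2O) gives (E)-4-[2-(3,5-dimethoxyphenoxy)-3,4,5-trimethoxyphenoxy]-3-ethoxybut-2-enoic acid F4. Oxalyl chloride then gives (E)-4-[2-(3,5-dimethoxyphenoxy)-3,4,5-trimethoxyphenoxy]-3-ethoxybut-2-enoyl chloride F5. Treating F5 with Et3N in toluene in the presence of 13, first at rt and then at 80 to 110 °C, should cause 1,4-dehydrochlorination to vinylketene 24, which passes through 25, 26 and 27 as in step 12. The fallback comes back to the route at 28.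

Step 23. Dealkylation across nineteen ether groups may stop short, and the twenty-fold phenol may oxidise in air during isolation, giving mixtures that cannot be separated as free phenols. The fallback isolates the product in protected form. It sets out from 50: after the BBr3 treatment and aqueous quench the crude material is acetylated (Ac2O, pyridine, cat. DMAP) to the icosaacetate of 51 F6, which is stable and can be purified on silica and separated from partly alkylated material. Acid-catalysed methanolysis (HCl generated from AcCl in MeOH, rt, argon) then releases the free phenols under non-oxidising, non-basic conditions and comes back to the route at 51.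

Further compounds
F1 | step 12 | {[6-(benzyloxy)-2,3,4-trimethoxyphenoxy]ethynyl}trimethylsilane | C[Si](C)(C)C#COc1c(OCc2ccccc2)cc(OC)c(OC)c1OC
F2 | step 12 | 5-[6-(benzyloxy)-2,3,4-trimethoxyphenoxy]-2-[2-(3,5-dimethoxyphenoxy)-3,4,5-trimethoxyphenoxy]-3-ethoxy-6-(trimethylsilyl)phenol | CCOc1cc(Oc2c(OCc3ccccc3)cc(OC)c(OC)c2OC)c([Si](C)(C)C)c(O)c1Oc1cc(OC)c(OC)c(OC)c1Oc1cc(OC)cc(OC)c1
F3 | step 11 | ethyl (E)-4-[2-(3,5-dimethoxyphenoxy)-3,4,5-trimethoxyphenoxy]-3-ethoxybut-2-enoate | CCOC(=O)/C=C(/OCC)COc1cc(OC)c(OC)c(OC)c1Oc1cc(OC)cc(OC)c1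
F4 | step 11 | (E)-4-[2-(3,5-dimethoxyphenoxy)-3,4,5-trimethoxyphenoxy]-3-ethoxybut-2-enoic acid | OC(=O)/C=C(/OCC)COc1cc(OC)c(OC)c(OC)c1Oc1cc(OC)cc(OC)c1
F5 | step 11 | (E)-4-[2-(3,5-dimethoxyphenoxy)-3,4,5-trimethoxyphenoxy]-3-ethoxybut-2-enoyl chloride | ClC(=O)/C=C(/OCC)COc1cc(OC)c(OC)c(OC)c1Oc1cc(OC)cc(OC)c1
F6 | step 23 | icosaacetate of 51 (every hydroxyl as its acetate) | CC(=O)Oc1cc(OC(C)=O)cc(Oc2c(Oc3c(OC(C)=O)cc(Oc4c(Oc5c(OC(C)=O)cc(Oc6c(Oc7c(OC(C)=O)cc(Oc8c(OC(C)=O)cc(OC(C)=O)cc8OC(C)=O)cc7OC(C)=O)cc(OC(C)=O)c(OC(C)=O)c6OC(C)=O)cc5OC(C)=O)cc(OC(C)=O)c(OC(C)=O)c4OC(C)=O)cc3OC(C)=O)cc(OC(C)=O)c(OC(C)=O)c2OC(C)=O)c1
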